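**Remark:** the target is read as (−)-epiafzelechin 3-O-gallate-(4β→6)-(−)-epicatechin 3-O-gallate (upper unit 2R,3R,4S with 2,3-cis/3,4-trans; lower unit 2R,3R); compounds 1, 2, 6, 10 and 14 are taken as commercial.

## Retrosynthetic overview

1. The last step is one hydrogenolysis that removes 13 benzyl ethers and two bromine caps from the protected dimer 20.
2. Key disconnection: both aryl bonds of upper C4, i.e. the C4–C4a bond that closes the upper pyran (C) ring and the C4–C6 interflavan bond, leading back to acyclic aldehyde 13 (C4 = CHO) and brominated epicatechin gallate 17.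
3. Enabling feature: upper C4 is a doubly benzylic CH between two phloroglucinol-type rings (C4a of the upper A ring, ortho to O1; C6 of the lower A ring, between O5 and O7) and next to the C3 galloyl ester, so it is the retron of an aldehyde carbon arylated twice, with the ester steering 3,4-trans.
4. Aldehyde 13 comes from cis-glycidol 5 (Z-olefination, Jacobsen epoxidation, reduction) by inverting phenoxide opening at the benzylic carbon with bromine-capped phenol 7, which sets upper C2 and C3; galloylation and oxidation follow.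
5. Nucleophile 17 comes from (−)-epicatechin (benzylation, C8 bromination, galloylation); the lower rings are from the chiral pool and the upper pyran ring is formed last, in step 13.

Key step: step 13

## Route

Step 1
Reactants: 1 4-(benzyloxy)benzaldehyde; 2 methyl 2-[bis(2,2,2-trifluoroethoxy)phosphoryl]acetate
Product: 3 methyl (Z)-3-[4-(benzyloxy)phenyl]prop-2-enoate
Conditions: KHMDS, 18-crown-6, THF, −78 °C
Reagents that add atoms: none
Why: Still–Gennari variant of the Horner–Wadsworth–Emmons olefination, in which the trifluoroethyl phosphonate under dissociating conditions eliminates faster than it equilibrates and should give the (Z)-cinnamate needed for a cis-epoxide.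

Step 2
Reactants: 3 methyl (Z)-3-[4-(benzyloxy)phenyl]prop-2-enoate
Product: 4 methyl (2S,3S)-3-[4-(benzyloxy)phenyl]oxirane-2-carboxylate (cis)
Conditions: (S,S)-Jacobsen Mn(salen)Cl (5 mol%), 4-phenylpyridine N-oxide (cat.), aq NaOCl (pH 11), CH2Cl2, 0 °C
Reagents that add atoms: sodium hypochlorite, [Na+].[O-]Cl
Why: Jacobsen–Katsuki epoxidation, for which cis-cinnamate esters are a favourable class; the (S,S)-salen ligand should set both epoxide carbons (benzylic carbon S), and any trans-epoxide formed by leakage is removed by chromatography.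

Step 3
Reactants: 4 methyl (2S,3S)-3-[4-(benzyloxy)phenyl]oxirane-2-carboxylate
Product: 5 [(2R,3S)-3-[4-(benzyloxy)phenyl]oxiran-2-yl]methanol (cis)
Conditions: NaBH4, MeOH/THF, 0 °C
Reagents that add atoms: none
Why: Borohydride reduction of the α-oxygen-activated glycidic ester to the epoxy alcohol, which should leave the epoxide and both stereocenters untouched (the descriptor at C2 changes only by priority).

Step 4
Reactants: 6 3,5-bis(benzyloxy)phenol
Product: 7 3,5-bis(benzyloxy)-2-bromophenol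
Conditions: NBS (1.0 equiv), i-Pr2NH (10 mol%), CH2Cl2, −78 → 0 °C
Reagents that add atoms: N-bromosuccinimide, O=C1CCC(=O)N1Br
Why: Amine-catalysed ortho-selective bromination of a phenol (N-bromoamine delivered by hydrogen bonding to the OH), stopped at the mono-ortho-bromide; the bromine is the temporary cap for the later C8 of the upper unit.

Step 5
Reactants: 5 [(2R,3S)-3-[4-(benzyloxy)phenyl]oxiran-2-yl]methanol; 7 3,5-bis(benzyloxy)-2-bromophenol
Product: 8 (2R,3R)-3-[3,5-bis(benzyloxy)-2-bromophenoxy]-3-[4-(benzyloxy)phenyl]propane-1,2-diol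
Conditions: 7 (1.5 equiv), aq NaOH (0.5 equiv), dioxane/H2O, 65 °C
Reagents that add atoms: none
Why: Base-mediated SN2 opening of a 3-aryl-2,3-epoxy alcohol by a phenoxide at the aryl-activated benzylic carbon, with inversion there, should turn the cis-epoxide into the threo aryloxy diol and so fix C2 (aryl ether) and C3 (carbinol) of the upper unit.

Step 6
Reactants: 8 (2R,3R)-3-[3,5-bis(benzyloxy)-2-bromophenoxy]-3-[4-(benzyloxy)phenyl]propane-1,2-diol
Product: 9 (1R,2R)-1-[3,5-bis(benzyloxy)-2-bromophenoxy]-1-[4-(benzyloxy)phenyl]-3-[(tert-butyldimethylsilyl)oxy]propan-2-ol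
Conditions: TBSCl (1.05 equiv), imidazole, CH2Cl2, 0 °C
Reagents that add atoms: tert-butyldimethylsilyl chloride, CC(C)(C)[Si](C)(C)Cl
Why: Selective silylation of the primary hydroxyl of a 1,2-diol by steric discrimination.

Step 7
Reactants: 9 (1R,2R)-1-[3,5-bis(benzyloxy)-2-bromophenoxy]-1-[4-(benzyloxy)phenyl]-3-[(tert-butyldimethylsilyl)oxy]propan-2-ol; 10 3,4,5-tris(benzyloxy)benzoic acid
Product: 11 (1R,2R)-1-[3,5-bis(benzyloxy)-2-bromophenoxy]-1-[4-(benzyloxy)phenyl]-3-[(tert-butyldimethylsilyl)oxy]propan-2-yl 3,4,5-tris(benzyloxy)benzoate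
Conditions: DCC, DMAP, CH2Cl2, rt
Reagents that add atoms: none
Why: Steglich esterification of the secondary alcohol, an acyl–oxygen bond formation that does not touch the carbinol stereocenter.

Step 8
Reactants: 11 (1R,2R)-1-[3,5-bis(benzyloxy)-2-bromophenoxy]-1-[4-(benzyloxy)phenyl]-3-[(tert-butyldimethylsilyl)oxy]propan-2-yl 3,4,5-tris(benzyloxy)benzoate
Product: 12 (1R,2R)-1-[3,5-bis(benzyloxy)-2-bromophenoxy]-1-[4-(benzyloxy)phenyl]-3-hydroxypropan-2-yl 3,4,5-tris(benzyloxy)benzoate
Conditions: HF·pyridine, pyridine, THF, 0 °C → rt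
Reagents that add atoms: none
Why: Fluoride cleavage of the silyl ether under weakly acidic buffered conditions, chosen because base-promoted 2→1 migration of the aroyl group is then not expected.

Step 9
Reactants: 12 (1R,2R)-1-[3,5-bis(benzyloxy)-2-bromophenoxy]-1-[4-(benzyloxy)phenyl]-3-hydroxypropan-2-yl 3,4,5-tris(benzyloxy)benzoate
Product: 13 (1R,2S)-1-[3,5-bis(benzyloxy)-2-bromophenoxy]-1-[4-(benzyloxy)phenyl]-3-oxopropan-2-yl 3,4,5-tris(benzyloxy)benzoate
Conditions: Dess–Martin periodinane, CH2Cl2, 0 °C → rt; used at once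
Reagents that add atoms: none
Why: Dess–Martin oxidation under non-basic conditions should give the α-acyloxy-β-aryloxy aldehyde without enolization or β-elimination of the aryloxide (the descriptor at the α-carbon changes only by priority).

Step 10
Reactants: 14 (−)-epicatechin
Product: 15 5,7,3',4'-tetra-O-benzyl-(−)-epicatechin
Conditions: BnBr (4.4 equiv), K2CO3, DMF, 0 °C → rt
Reagents that add atoms: benzyl bromide, BrCc1ccccc1
Why: Williamson etherification of the four phenols, selective over the secondary alcohol by acidity, with C2 and C3 untouched.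

Step 11
Reactants: 15 5,7,3',4'-tetra-O-benzyl-(−)-epicatechin
Product: 16 8-bromo-5,7,3',4'-tetra-O-benzyl-(−)-epicatechin
Conditions: NBS (1.0 equiv), CH2Cl2, −78 °C → rt
Reagents that add atoms: N-bromosuccinimide, O=C1CCC(=O)N1Br
Why: Electrophilic aromatic bromination, which on 5,7-di-O-benzyl flavans goes to C8 (ortho to the ring oxygen, the less hindered A-ring position) and so blocks C8 while leaving C6 free.

Step 12
Reactants: 16 8-bromo-5,7,3',4'-tetra-O-benzyl-(−)-epicatechin; 10 3,4,5-tris(benzyloxy)benzoic acid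
Product: 17 8-bromo-5,7,3',4'-tetra-O-benzyl-(−)-epicatechin 3-O-[3,4,5-tris(benzyloxy)benzoate]
Conditions: DCC, DMAP, CH2Cl2, rt
Reagents that add atoms: none
Why: Steglich esterification of the 3-hydroxyl with retention at C3.

Step 13
Reactants: 13 (1R,2S)-1-[3,5-bis(benzyloxy)-2-bromophenoxy]-1-[4-(benzyloxy)phenyl]-3-oxopropan-2-yl 3,4,5-tris(benzyloxy)benzoate; 17 8-bromo-5,7,3',4'-tetra-O-benzyl-(−)-epicatechin 3-O-[3,4,5-tris(benzyloxy)benzoate]
Product: 20 8-bromo-5,7,4'-tri-O-benzyl-3-O-(tri-O-benzylgalloyl)epiafzelechin-(4β→6)-8-bromo-5,7,3',4'-tetra-O-benzyl-3-O-(tri-O-benzylgalloyl)epicatechin, via flavan-4-ol 18 (not isolated), via C4 flavanyl cation 19 (not isolated)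
Conditions: 17 (3 equiv, excess recovered), TMSOTf (0.3 equiv), 4 Å MS, CH2Cl2, −40 → −10 °C, slow addition of 13; then aq NaHCO3
Reagents that add atoms: none
Why: Proposed new method: the acid activates the aldehyde of 13, the only free ortho carbon of its bromine-capped phloroglucinol ether ring attacks the carbonyl carbon (intramolecular Friedel–Crafts hydroxyalkylation, 6-exo-trig at C=O, closing the pyran ring through the C4–C4a bond) to give flavan-4-ol 18, which ionizes to the doubly oxygen-stabilized benzylic cation 19 (in equilibrium with the dioxolanylium bridged by the 3-O-galloyl group) and is captured by C6 of 17 (Friedel–Crafts alkylation); should 17 add to the aldehyde first, the cation stabilized by the lower A ring closes the same C4–C4a bond and the same product results. The closest known reactions are the acid-mediated cyclization of 3-aryloxypropanals to chroman-4-ols, the Lewis-acid coupling of C4-oxygenated 3-O-acyl flavans with flavan nucleophiles, and the one-pot double arylation of aldehydes to diarylmethanes; new is their fusion into one cascade on an acyclic aldehyde. The one new stereocenter, C4, is set in the last C–C bond formation: with the 2-aryl group equatorial and the 3-O-galloyl group axial in the half-chair, the arene enters anti to the C3–O bond (opening of the acyloxonium, axial attack), which should give the 3,4-trans (4β) product. Needed selectivities are C6 rather than C8 on the lower unit (secured by the C8 bromine of 17), no self-condensation of the upper half (its future C8 carries bromine, so only a hindered C6-type site of the same low reactivity as that of 17 remains, and 17 is in excess while 13 is kept dilute by slow addition), and no ionization of the acyclic benzylic aryl ether at C2 (catalytic acid, low temperature).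

Step 14
Reactants: 20 8-bromo-5,7,4'-tri-O-benzyl-3-O-(tri-O-benzylgalloyl)epiafzelechin-(4β→6)-8-bromo-5,7,3',4'-tetra-O-benzyl-3-O-(tri-O-benzylgalloyl)epicatechin
Product: 21 (−)-epiafzelechin 3-O-gallate-(4β→6)-(−)-epicatechin 3-O-gallate (CNP0169607.1)
Conditions: H2 (1 atm), Pd(OH)2/C, Et3N (2.2 equiv), THF/MeOH/H2O, rt; filtration, Sephadex LH-20
Reagents that add atoms: none
Why: Catalytic hydrogenolysis of the thirteen benzyl ethers with concurrent hydrodebromination of both aryl bromides (Pearlman's catalyst, amine as HBr scavenger), conditions under which the benzoate esters, the C2–O bonds and the interflavan bond should survive.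

## Compound list

1 | 4-(benzyloxy)benzaldehyde | O=Cc1ccc(OCc2ccccc2)cc1 | starting material
2 | methyl 2-[bis(2,2,2-trifluoroethoxy)phosphoryl]acetate | COC(=O)CP(=O)(OCC(F)(F)F)OCC(F)(F)F | starting material
3 | methyl (Z)-3-[4-(benzyloxy)phenyl]prop-2-enoate | COC(=O)/C=C\c1ccc(OCc2ccccc2)cc1 | intermediate
4 | methyl (2S,3S)-3-[4-(benzyloxy)phenyl]oxirane-2-carboxylate | COC(=O)[C@H]1O[C@H]1c1ccc(OCc2ccccc2)cc1 | intermediate
5 | [(2R,3S)-3-[4-(benzyloxy)phenyl]oxiran-2-yl]methanol | OC[C@H]1O[C@H]1c1ccc(OCc2ccccc2)cc1 | intermediate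
6 | 3,5-bis(benzyloxy)phenol | Oc1cc(OCc2ccccc2)cc(OCc2ccccc2)c1 | starting material
7 | 3,5-bis(benzyloxy)-2-bromophenol | Oc1cc(OCc2ccccc2)cc(OCc2ccccc2)c1Br | intermediate
8 | (2R,3R)-3-[3,5-bis(benzyloxy)-2-bromophenoxy]-3-[4-(benzyloxy)phenyl]propane-1,2-diol | OC[C@@H](O)[C@H](Oc1cc(OCc2ccccc2)cc(OCc2ccccc2)c1Br)c1ccc(OCc2ccccc2)cc1 | intermediate
9 | (1R,2R)-1-[3,5-bis(benzyloxy)-2-bromophenoxy]-1-[4-(benzyloxy)phenyl]-3-[(tert-butyldimethylsilyl)oxy]propan-2-ol | CC(C)(C)[Si](C)(C)OC[C@@H](O)[C@H](Oc1cc(OCc2ccccc2)cc(OCc2ccccc2)c1Br)c1ccc(OCc2ccccc2)cc1 | intermediate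
10 | 3,4,5-tris(benzyloxy)benzoic acid | OC(=O)c1cc(OCc2ccccc2)c(OCc2ccccc2)c(OCc2ccccc2)c1 | starting material
11 | (1R,2R)-1-[3,5-bis(benzyloxy)-2-bromophenoxy]-1-[4-(benzyloxy)phenyl]-3-[(tert-butyldimethylsilyl)oxy]propan-2-yl 3,4,5-tris(benzyloxy)benzoate | CC(C)(C)[Si](C)(C)OC[C@@H](OC(=O)c1cc(OCc2ccccc2)c(OCc2ccccc2)c(OCc2ccccc2)c1)[C@H](Oc1cc(OCc2ccccc2)cc(OCc2ccccc2)c1Br)c1ccc(OCc2ccccc2)cc1 | intermediate
12 | (1R,2R)-1-[3,5-bis(benzyloxy)-2-bromophenoxy]-1-[4-(benzyloxy)phenyl]-3-hydroxypropan-2-yl 3,4,5-tris(benzyloxy)benzoate | OC[C@@H](OC(=O)c1cc(OCc2ccccc2)c(OCc2ccccc2)c(OCc2ccccc2)c1)[C@H](Oc1cc(OCc2ccccc2)cc(OCc2ccccc2)c1Br)c1ccc(OCc2ccccc2)cc1 | intermediate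
13 | (1R,2S)-1-[3,5-bis(benzyloxy)-2-bromophenoxy]-1-[4-(benzyloxy)phenyl]-3-oxopropan-2-yl 3,4,5-tris(benzyloxy)benzoate | O=C[C@@H](OC(=O)c1cc(OCc2ccccc2)c(OCc2ccccc2)c(OCc2ccccc2)c1)[C@H](Oc1cc(OCc2ccccc2)cc(OCc2ccccc2)c1Br)c1ccc(OCc2ccccc2)cc1 | intermediate
14 | (−)-epicatechin | O[C@@H]1Cc2c(O)cc(O)cc2O[C@@H]1c1ccc(O)c(O)c1 | starting material
15 | 5,7,3',4'-tetra-O-benzyl-(−)-epicatechin | O[C@@H]1Cc2c(OCc3ccccc3)cc(OCc3ccccc3)cc2O[C@@H]1c1ccc(OCc2ccccc2)c(OCc2ccccc2)c1 | intermediate
16 | 8-bromo-5,7,3',4'-tetra-O-benzyl-(−)-epicatechin | O[C@@H]1Cc2c(OCc3ccccc3)cc(OCc3ccccc3)c(Br)c2O[C@@H]1c1ccc(OCc2ccccc2)c(OCc2ccccc2)c1 | intermediate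
17 | 8-bromo-5,7,3',4'-tetra-O-benzyl-(−)-epicatechin 3-O-[3,4,5-tris(benzyloxy)benzoate] | O=C(O[C@@H]1Cc2c(OCc3ccccc3)cc(OCc3ccccc3)c(Br)c2O[C@@H]1c1ccc(OCc2ccccc2)c(OCc2ccccc2)c1)c1cc(OCc2ccccc2)c(OCc2ccccc2)c(OCc2ccccc2)c1 | intermediate
18 | 8-bromo-5,7,4'-tri-O-benzyl-3-O-(tri-O-benzylgalloyl)epiafzelechin-4-ol (2,3-cis flavan-4-ol, both C4 epimers or their silyl ethers) | O=C(O[C@@H]1C(O)c2c(OCc3ccccc3)cc(OCc3ccccc3)c(Br)c2O[C@@H]1c1ccc(OCc2ccccc2)cc1)c1cc(OCc2ccccc2)c(OCc2ccccc2)c(OCc2ccccc2)c1 | intermediate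
19 | C4 flavanyl cation of 18 (benzylic cation, also describable as the 3-O-acyl-bridged dioxolanylium) | O=C(O[C@@H]1[CH+]c2c(OCc3ccccc3)cc(OCc3ccccc3)c(Br)c2O[C@@H]1c1ccc(OCc2ccccc2)cc1)c1cc(OCc2ccccc2)c(OCc2ccccc2)c(OCc2ccccc2)c1 | intermediate
20 | 8-bromo-5,7,4'-tri-O-benzyl-3-O-(tri-O-benzylgalloyl)epiafzelechin-(4β→6)-8-bromo-5,7,3',4'-tetra-O-benzyl-3-O-(tri-O-benzylgalloyl)epicatechin | O=C(O[C@@H]1[C@@H](c2c(OCc3ccccc3)c(Br)c4c(c2OCc2ccccc2)C[C@@H](OC(=O)c2cc(OCc3ccccc3)c(OCc3ccccc3)c(OCc3ccccc3)c2)[C@@H](c2ccc(OCc3ccccc3)c(OCc3ccccc3)c2)O4)c2c(OCc3ccccc3)cc(OCc3ccccc3)c(Br)c2O[C@@H]1c1ccc(OCc2ccccc2)cc1)c1cc(OCc2ccccc2)c(OCc2ccccc2)c(OCc2ccccc2)c1 | intermediate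
21 | (−)-epiafzelechin 3-O-gallate-(4β→6)-(−)-epicatechin 3-O-gallate | O=C(O[C@@H]1[C@@H](c2c(O)cc3c(c2O)C[C@@H](OC(=O)c2cc(O)c(O)c(O)c2)[C@@H](c2ccc(O)c(O)c2)O3)c2c(O)cc(O)cc2O[C@@H]1c1ccc(O)cc1)c1cc(O)c(O)c(O)c1 | target

## Step count and risks

Total steps: 14. Longest linear sequence: 10 steps (1, 2, 3, 5, 6, 7, 8, 9, 13, 14).

**Step 13 (the step proposed as new).** Three processes may spoil it: the C4 cation may be captured by the free C6-type position of another upper-half molecule instead of by the deactivated C6 of 17, giving oligomers; the acyclic benzylic aryl ether may ionize before ring closure and scramble C2; or the cascade may stall at the flavan-4-ol stage. The fallback separates the two bond formations with known chemistry. It sets out from 13, which is cyclized with camphorsulfonic acid in CH2Cl2 containing 2-ethoxyethanol (acetal formation, intramolecular Friedel–Crafts closure of the C4–C4a bond, solvolytic trapping at C4). This should give the isolable electrophile 8-bromo-5,7,4'-tri-O-benzyl-4β-(2-ethoxyethoxy)-3-O-(tri-O-benzylgalloyl)epiafzelechin F1. F1 is then coupled with 17 (3 equiv) under TMSOTf in CH2Cl2 at −40 °C, the standard coupling of 4-alkoxy-3-O-acyl flavans, and the route is rejoined at 20.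

**Step 5.** The epoxy alkoxide may undergo Payne rearrangement followed by attack at the terminal carbon, hydroxide may compete as nucleophile, or the p-alkoxybenzylic carbon may open with partial SN1 character and lose configuration. The fallback opens the ester instead of the alcohol. It sets out from 4, which is treated with 7 and substoichiometric Cs2CO3 in MeCN at rt (no free alkoxide, so no Payne pathway; the ester directs attack to the benzylic carbon). This should give methyl (2S,3R)-3-[3,5-bis(benzyloxy)-2-bromophenoxy]-3-[4-(benzyloxy)phenyl]-2-hydroxypropanoate F2 with inversion. Reduction of F2 with LiBH4 in THF at 0 °C rejoins the route at 8.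

**Step 4.** Bromination of the triply activated ring may show poor ortho/para discrimination and run on to dibromides. The fallback replaces electrophilic bromination by directed ortho-metalation. It sets out from 6, which is carbamoylated (Et2NCOCl, K2CO3, MeCN) to 3,5-bis(benzyloxy)phenyl N,N-diethylcarbamate F3. F3 is lithiated between the carbamate and the neighbouring benzyloxy group (s-BuLi, TMEDA, THF, −78 °C) and quenched with 1,2-dibromotetrafluoroethane to give 3,5-bis(benzyloxy)-2-bromophenyl N,N-diethylcarbamate F4. Hydrolysis of F4 (KOH, EtOH/H2O, reflux) rejoins the route at 7.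

Further compounds
F1 | step 13 | 8-bromo-5,7,4'-tri-O-benzyl-4β-(2-ethoxyethoxy)-3-O-(tri-O-benzylgalloyl)epiafzelechin | O=C(O[C@@H]1[C@@H](OCCOCC)c2c(OCc3ccccc3)cc(OCc3ccccc3)c(Br)c2O[C@@H]1c1ccc(OCc2ccccc2)cc1)c1cc(OCc2ccccc2)c(OCc2ccccc2)c(OCc2ccccc2)c1
F2 | step 5 | methyl (2S,3R)-3-[3,5-bis(benzyloxy)-2-bromophenoxy]-3-[4-(benzyloxy)phenyl]-2-hydroxypropanoate | COC(=O)[C@@H](O)[C@H](Oc1cc(OCc2ccccc2)cc(OCc2ccccc2)c1Br)c1ccc(OCc2ccccc2)cc1
F3 | step 4 | 3,5-bis(benzyloxy)phenyl N,N-diethylcarbamate | CCN(CC)C(=O)Oc1cc(OCc2ccccc2)cc(OCc2ccccc2)c1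
F4 | step 4 | 3,5-bis(benzyloxy)-2-bromophenyl N,N-diethylcarbamate | CCN(CC)C(=O)Oc1cc(OCc2ccccc2)cc(OCc2ccccc2)c1Br
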